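The flavan is cut across ring C at C3–C4 and O1–C2. Because O1 and C4 are both attached to ring A (through C8a and C4a), ring A with C4 as its exocyclic carbon, carrying ring D, is an ortho-quinone methide. A chiral phosphoric acid should release this species from a racemic, benzyl-protected ortho-hydroxybenzhydrol and steer N-vinylacetamide onto one face, which closes the pyran ring C and fixes C4 (R) in a single operation. The C2 acetamido group then serves as a leaving group: hydrolysis, sulfone formation and trans-selective arylzinc substitution bring in ring B, and acylation of ring D and global hydrogenolysis finish the synthesis.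

Key step: step 5

Remarks on the chemistry
- Stereochemistry: target 21 is (2S,4R), 2,4-trans. Cycloadduct 11 is (2R,4R), 2,4-cis. C4 is set in step 5 and never touched again; C2 is reset in step 8.
- Precursor design: every phenol except the one needed for quinone methide formation is a benzyl ether, so one hydrogenolysis ends the route. The free ortho-phenol would destroy one equivalent of the aryllithium in step 4, so it is converted to its sodium salt first. Benzhydrol 8 ionises easily; it is quenched with water only, purified on Et3N-deactivated silica and used promptly.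
- Catalyst and auxiliary: the route is written for the phosphoric acid enantiomer that gives 4R. The sense of induction is to be confirmed on the first run. In the fallback to step 5, the (1S,2R)-auxiliary is assumed to give 4R, subject to the same check; if its sense is opposite, the antipode of the auxiliary is used with no other change.

Step 1
Reactants: 1 phloroglucinol
Product: 2 1,3,5-tris(benzyloxy)benzene
Conditions: BnBr (3.3 equiv), K2CO3, DMF, rt
Reagents that add atoms: benzyl bromide, BrCc1ccccc1
Why: Williamson ether synthesis in a polar aprotic solvent favours O- over C-benzylation of the three phenoxides, and C-benzylated by-products are removed by crystallisation.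

Step 2
Reactants: 2 1,3,5-tris(benzyloxy)benzene
Product: 3 2-bromo-1,3,5-tris(benzyloxy)benzene
Conditions: NBS (1.0 equiv), CH2Cl2, −78 → 0 °C
Reagents that add atoms: N-bromosuccinimide, O=C1CCC(=O)N1Br
Why: Electrophilic aromatic bromination of the strongly activated triether with one equivalent of reagent at low temperature should stop at the monobromide, the three open positions being equivalent.

Step 3
Reactants: 4 2,4-dihydroxybenzaldehyde
Product: 5 4-(benzyloxy)-2-hydroxybenzaldehyde
Conditions: BnBr (1.0 equiv), NaHCO3, KI (cat.), MeCN, reflux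
Reagents that add atoms: benzyl bromide, BrCc1ccccc1
Why: Williamson ether synthesis with a weak base is regioselective because the 2-hydroxyl is hydrogen-bonded to the formyl group and less acidic, so only the 4-hydroxyl is alkylated.

Step 4
Reactants: 3 2-bromo-1,3,5-tris(benzyloxy)benzene; 5 4-(benzyloxy)-2-hydroxybenzaldehyde
Product: 8 (4-benzyloxy-2-hydroxyphenyl)[2,4,6-tris(benzyloxy)phenyl]methanol (racemic), via aryllithium 6 (not isolated), via sodium phenolate 7 (not isolated)
Conditions: 3, n-BuLi, THF, −78 °C; separately 5, NaH, THF, 0 °C; combine at −78 → 0 °C; H2O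
Reagents that add atoms: none
Why: Bromine–lithium exchange followed by 1,2-addition of the aryllithium to the aldehyde, whose phenol is masked beforehand as the sodium salt so that no aryllithium is lost to protonation; the carbinol centre is deliberately racemic because step 5 erases it.

Step 5
Reactants: 8 (4-benzyloxy-2-hydroxyphenyl)[2,4,6-tris(benzyloxy)phenyl]methanol; 9 N-vinylacetamide
Product: 11 N-{(2R,4R)-7-(benzyloxy)-4-[2,4,6-tris(benzyloxy)phenyl]-3,4-dihydro-2H-chromen-2-yl}acetamide (2,4-cis), via ortho-quinone methide 10 (not isolated)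
Conditions: 3,3'-bis(2,4,6-triisopropylphenyl)-1,1'-binaphthyl-2,2'-diyl hydrogen phosphate (5 mol%, whichever enantiomer leads to the 4R series), 9 (1.5 equiv), CHCl3, 0 °C → rt
Reagents that add atoms: none
Why: The phosphoric acid protonates the benzylic hydroxyl of 8, water leaves, and quinone methide 10 stays hydrogen-bonded to the phosphate through its carbonyl oxygen while the phosphoryl oxygen holds the N–H of 9; the enamide β-carbon then bonds to the exocyclic carbon (C3–C4) and the ring A oxygen collapses onto the N-acyliminium carbon (O1–C2). This is the established chiral phosphoric acid catalysed inverse-electron-demand hetero-Diels–Alder reaction, a formal (4+2) cycloaddition, of ortho-quinone methides generated from ortho-hydroxybenzhydrols with enamides. Ring C closes as a six-membered (4+2) annulation with O1–C8a–C4a–C4 as the four-atom unit and C3–C2 as the two-atom unit, highly asynchronous, the last bond O1–C2 forming by capture of the iminium carbon by the phenolic oxygen. C4 is set by the catalyst, whose 3,3'-aryl groups leave one face of the planar quinone methide open to the phosphate-bound enamide; C2 is set relative to C4 by the doubly hydrogen-bonded endo-like arrangement (cis) and is not needed later. The step needs enantiofacial selectivity at C4 and trapping by the enamide faster than self-condensation; the free ortho-oxygen and the amide N–H provide the two-point binding, and ring D, twisted out of plane by its two ortho benzyloxy groups, together with the para benzyloxy group of ring A makes 10 long-lived yet hindered towards dimerisation, so the excess enamide should win.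

Step 6
Reactants: 11 N-{(2R,4R)-7-(benzyloxy)-4-[2,4,6-tris(benzyloxy)phenyl]-3,4-dihydro-2H-chromen-2-yl}acetamide
Product: 12 (4R)-7-(benzyloxy)-4-[2,4,6-tris(benzyloxy)phenyl]-3,4-dihydro-2H-chromen-2-ol (both C2 epimers)
Conditions: 1 M aq. HCl, THF, 40 °C
Reagents that add atoms: water, O
Why: Acid-catalysed hydrolysis of the N-acyl N,O-acetal proceeds by loss of acetamide and capture of the resulting cation by water, and C4 is not involved, so its configuration should be retained.

Step 7
Reactants: 12 (4R)-7-(benzyloxy)-4-[2,4,6-tris(benzyloxy)phenyl]-3,4-dihydro-2H-chromen-2-ol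
Product: 13 (4R)-7-(benzyloxy)-2-(phenylsulfonyl)-4-[2,4,6-tris(benzyloxy)phenyl]-3,4-dihydro-2H-chromene (both C2 epimers)
Conditions: PhSO2H, CaCl2, CH2Cl2, rt
Reagents that add atoms: benzenesulfinic acid, OS(=O)c1ccccc1
Why: Lactol-to-anomeric-sulfone exchange: the sulfinic acid ionises the lactol to the cyclic oxocarbenium ion, sulfinate adds through sulfur and CaCl2 takes up the water, and either C2 epimer serves in step 8.

Step 8
Reactants: 13 (4R)-7-(benzyloxy)-2-(phenylsulfonyl)-4-[2,4,6-tris(benzyloxy)phenyl]-3,4-dihydro-2H-chromene; 14 1-(benzyloxy)-4-bromobenzene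
Product: 17 (2S,4R)-7-(benzyloxy)-2-[4-(benzyloxy)phenyl]-4-[2,4,6-tris(benzyloxy)phenyl]-3,4-dihydro-2H-chromene (2,4-trans), via arylmagnesium bromide 15 (not isolated), via arylzinc bromide 16 (not isolated)
Conditions: 14, Mg, THF, 40 °C; ZnBr2, THF, 0 °C → rt; then 13, THF, rt
Reagents that add atoms: none
Why: Substitution of a 2-sulfonyl cyclic ether by an organozinc reagent: the zinc and magnesium halides ionise the sulfone to the chromanyl oxocarbenium ion, in whose half-chair ring D sits pseudoaxial at C4 to avoid the peri hydrogen at C5, so the aryl group should be delivered to C2 from the opposite face and C2 set S (2,4-trans) under substrate control from C4.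

Step 9
Reactants: 17 (2S,4R)-7-(benzyloxy)-2-[4-(benzyloxy)phenyl]-4-[2,4,6-tris(benzyloxy)phenyl]-3,4-dihydro-2H-chromene; 18 dodecanoic acid
Product: 20 1-{2,4,6-tris(benzyloxy)-3-[(2S,4R)-7-(benzyloxy)-2-[4-(benzyloxy)phenyl]-3,4-dihydro-2H-chromen-4-yl]phenyl}dodecan-1-one, via mixed anhydride 19 (not isolated)
Conditions: 18, (CF3CO)2O, CH2Cl2, 0 °C; then 17, 0 °C → rt
Reagents that add atoms: none
Why: Friedel–Crafts acylation by the mixed carboxylic trifluoroacetic anhydride should go to ring D, a phloroglucinol triether far more nucleophilic than the resorcinol-type ring A or the monoalkoxy ring B, and its two open positions are equivalent, so one ketone is expected.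

Step 10
Reactants: 20 1-{2,4,6-tris(benzyloxy)-3-[(2S,4R)-7-(benzyloxy)-2-[4-(benzyloxy)phenyl]-3,4-dihydro-2H-chromen-4-yl]phenyl}dodecan-1-one
Product: 21 (+)-myristinin A
Conditions: H2 (1 atm), Pd(OH)2/C, EtOAc–MeOH, rt
Reagents that add atoms: none
Why: Catalytic hydrogenolysis should cleave the five benzyl aryl ethers while the hydrogen-bonded, electron-rich aryl ketone and the C2–O1 bond survive at atmospheric pressure if the reaction is stopped at full debenzylation, and neither stereocentre is affected.

Compound list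
1 | phloroglucinol | Oc1cc(O)cc(O)c1 | starting material
2 | 1,3,5-tris(benzyloxy)benzene | c1c(OCc2ccccc2)cc(OCc2ccccc2)cc1OCc1ccccc1 | intermediate
3 | 2-bromo-1,3,5-tris(benzyloxy)benzene | Brc1c(OCc2ccccc2)cc(OCc2ccccc2)cc1OCc1ccccc1 | intermediate
4 | 2,4-dihydroxybenzaldehyde | O=Cc1ccc(O)cc1O | starting material
5 | 4-(benzyloxy)-2-hydroxybenzaldehyde | O=Cc1ccc(OCc2ccccc2)cc1O | intermediate
6 | [2,4,6-tris(benzyloxy)phenyl]lithium | [Li]c1c(OCc2ccccc2)cc(OCc2ccccc2)cc1OCc1ccccc1 | intermediate
7 | sodium 5-(benzyloxy)-2-formylphenolate | [Na+].[O-]c1cc(OCc2ccccc2)ccc1C=O | intermediate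
8 | (4-benzyloxy-2-hydroxyphenyl)[2,4,6-tris(benzyloxy)phenyl]methanol, racemic | c1c(OCc2ccccc2)cc(OCc2ccccc2)c(C(O)c2ccc(OCc3ccccc3)cc2O)c1OCc1ccccc1 | intermediate
9 | N-vinylacetamide | C=CNC(C)=O | starting material
10 | 3-(benzyloxy)-6-{[2,4,6-tris(benzyloxy)phenyl]methylidene}cyclohexa-2,4-dien-1-one | O=C1C=C(OCc2ccccc2)C=CC1=Cc1c(OCc2ccccc2)cc(OCc2ccccc2)cc1OCc1ccccc1 | intermediate
11 | N-{(2R,4R)-7-(benzyloxy)-4-[2,4,6-tris(benzyloxy)phenyl]-3,4-dihydro-2H-chromen-2-yl}acetamide (2,4-cis) | c1c(OCc2ccccc2)cc(OCc2ccccc2)c([C@@H]2C[C@H](NC(C)=O)Oc3cc(OCc4ccccc4)ccc32)c1OCc1ccccc1 | intermediate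
12 | (4R)-7-(benzyloxy)-4-[2,4,6-tris(benzyloxy)phenyl]-3,4-dihydro-2H-chromen-2-ol, both C2 epimers | c1c(OCc2ccccc2)cc(OCc2ccccc2)c([C@@H]2CC(O)Oc3cc(OCc4ccccc4)ccc32)c1OCc1ccccc1 | intermediate
13 | (4R)-7-(benzyloxy)-2-(phenylsulfonyl)-4-[2,4,6-tris(benzyloxy)phenyl]-3,4-dihydro-2H-chromene, both C2 epimers | c1c(OCc2ccccc2)cc(OCc2ccccc2)c([C@@H]2CC(S(=O)(=O)c3ccccc3)Oc3cc(OCc4ccccc4)ccc32)c1OCc1ccccc1 | intermediate
14 | 1-(benzyloxy)-4-bromobenzene | Brc1ccc(OCc2ccccc2)cc1 | starting material
15 | [4-(benzyloxy)phenyl]magnesium bromide | Br[Mg]c1ccc(OCc2ccccc2)cc1 | intermediate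
16 | [4-(benzyloxy)phenyl]zinc bromide | Br[Zn]c1ccc(OCc2ccccc2)cc1 | intermediate
17 | (2S,4R)-7-(benzyloxy)-2-[4-(benzyloxy)phenyl]-4-[2,4,6-tris(benzyloxy)phenyl]-3,4-dihydro-2H-chromene (2,4-trans) | c1c(OCc2ccccc2)cc(OCc2ccccc2)c([C@@H]2C[C@@H](c3ccc(OCc4ccccc4)cc3)Oc3cc(OCc4ccccc4)ccc32)c1OCc1ccccc1 | intermediate
18 | dodecanoic acid | CCCCCCCCCCCC(=O)O | starting material
19 | dodecanoic trifluoroacetic anhydride | CCCCCCCCCCCC(=O)OC(=O)C(F)(F)F | intermediate
20 | 1-{2,4,6-tris(benzyloxy)-3-[(2S,4R)-7-(benzyloxy)-2-[4-(benzyloxy)phenyl]-3,4-dihydro-2H-chromen-4-yl]phenyl}dodecan-1-one | CCCCCCCCCCCC(=O)c1c(OCc2ccccc2)cc(OCc2ccccc2)c([C@@H]2C[C@@H](c3ccc(OCc4ccccc4)cc3)Oc3cc(OCc4ccccc4)ccc32)c1OCc1ccccc1 | intermediate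
21 | (+)-myristinin A, 1-{2,4,6-trihydroxy-3-[(2S,4R)-7-hydroxy-2-(4-hydroxyphenyl)-3,4-dihydro-2H-chromen-4-yl]phenyl}dodecan-1-one | CCCCCCCCCCCC(=O)c1c(O)cc(O)c([C@@H]2C[C@@H](c3ccc(O)cc3)Oc3cc(O)ccc32)c1O | target

Total step count: 10
Longest linear sequence: 9 (steps 1, 2, 4, 5, 6, 7, 8, 9, 10; step 3 is a one-step branch)

Steps most likely to fail

Step 5. The hindered, doubly ortho-substituted ring D may prevent the catalyst from discriminating the two faces of the quinone methide. The quinone methide may also be consumed by self-condensation or by Friedel–Crafts attack of a second ring D before the enamide traps it. The fallback keeps the quinone methide but generates it under anionic conditions and takes the facial control from a chiral auxiliary on the two-carbon partner. It sets out from aldehyde 5 and aryllithium 6 (made from 3 as in step 4) and returns at lactol 12. Aldehyde 5 would be acylated (Boc2O, i-Pr2NEt, cat. DMAP, CH2Cl2) to 5-(benzyloxy)-2-formylphenyl tert-butyl carbonate F1. Commercial (1S,2R)-2-phenylcyclohexanol would be vinylated ([Ir(cod)Cl]2, Na2CO3, vinyl acetate, toluene, 100 °C) to (1S,2R)-2-phenylcyclohexyl vinyl ether F2. Addition of 6 to F1 at −78 °C in THF in the presence of F2, then MgBr2·OEt2 and slow warming, should cause carbonate migration to the new alkoxide and elimination to the same quinone methide 10. Endo cycloaddition with F2, whose phenyl group shields one face of the enol ether, should then give (2R,4R)-7-(benzyloxy)-2-{[(1S,2R)-2-phenylcyclohexyl]oxy}-4-[2,4,6-tris(benzyloxy)phenyl]-3,4-dihydro-2H-chromene F3. Mild aqueous acid (HCl, THF–H2O) would hydrolyse the acetal to 12 and return the auxiliary.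

Step 8. The oxocarbenium ion may lose a C3 proton to give a 4H-chromene, may be attacked by a second ring D, or may be arylated with poor facial selectivity at C2. The fallback forms the C2–aryl bond on the open chain and closes O1–C2 with inversion; it sets out from lactol 12 and returns at 17. Excess Grignard reagent 15 (THF, 0 °C) adds to the hydroxy-aldehyde tautomer of 12 to give (3R)-3-[4-(benzyloxy)-2-hydroxyphenyl]-1-[4-(benzyloxy)phenyl]-3-[2,4,6-tris(benzyloxy)phenyl]propan-1-ol F4 as a mixture of carbinol epimers. MnO2 (CH2Cl2) oxidises the electron-rich benzylic alcohol to (3R)-3-[4-(benzyloxy)-2-hydroxyphenyl]-1-[4-(benzyloxy)phenyl]-3-[2,4,6-tris(benzyloxy)phenyl]propan-1-one F5. Corey–Bakshi–Shibata reduction ((S)-2-methyl-CBS-oxazaborolidine, BH3·SMe2 in excess because of the phenol, THF) should give (1R,3R)-3-[4-(benzyloxy)-2-hydroxyphenyl]-1-[4-(benzyloxy)phenyl]-3-[2,4,6-tris(benzyloxy)phenyl]propan-1-ol F6 under catalyst control. Mitsunobu cyclisation (PPh3, DIAD, THF, 0 °C) then lets the phenol displace the activated carbinol with inversion, giving the 2S, 2,4-trans flavan 17.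

Step 9. Trifluoroacetic acid released during the acylation may reversibly open the benzylic C2–O1 bond and epimerise C2. It may also cleave a benzyl ether next to the new ketone, and some acylation may occur on ring A. The fallback avoids acid by making ring D the nucleophile as an aryllithium; it sets out from 17 and returns at 20. NBS (1.0 equiv, CH2Cl2, −78 °C) should brominate the most electron-rich ring to give (2S,4R)-7-(benzyloxy)-2-[4-(benzyloxy)phenyl]-4-[3-bromo-2,4,6-tris(benzyloxy)phenyl]-3,4-dihydro-2H-chromene F7. Acid 18 is converted (1,1'-carbonyldiimidazole, then MeNHOMe·HCl, CH2Cl2) to N-methoxy-N-methyldodecanamide F8. Bromine–lithium exchange on F7 (n-BuLi, THF, −78 °C) and Weinreb ketone synthesis with F8 then give ketone 20.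

Further compounds
F1 | step 5 | 5-(benzyloxy)-2-formylphenyl tert-butyl carbonate | O=Cc1ccc(OCc2ccccc2)cc1OC(=O)OC(C)(C)C
F2 | step 5 | (1S,2R)-2-phenylcyclohexyl vinyl ether | C=CO[C@H]1CCCC[C@@H]1c1ccccc1
F3 | step 5 | (2R,4R)-7-(benzyloxy)-2-{[(1S,2R)-2-phenylcyclohexyl]oxy}-4-[2,4,6-tris(benzyloxy)phenyl]-3,4-dihydro-2H-chromene | c1c(OCc2ccccc2)cc(OCc2ccccc2)c([C@@H]2C[C@H](O[C@H]3CCCC[C@@H]3c3ccccc3)Oc3cc(OCc4ccccc4)ccc32)c1OCc1ccccc1
F4 | step 8 | (3R)-3-[4-(benzyloxy)-2-hydroxyphenyl]-1-[4-(benzyloxy)phenyl]-3-[2,4,6-tris(benzyloxy)phenyl]propan-1-ol, both C1 epimers | c1c(OCc2ccccc2)cc(OCc2ccccc2)c([C@@H](c2ccc(OCc3ccccc3)cc2O)CC(O)c2ccc(OCc3ccccc3)cc2)c1OCc1ccccc1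
F5 | step 8 | (3R)-3-[4-(benzyloxy)-2-hydroxyphenyl]-1-[4-(benzyloxy)phenyl]-3-[2,4,6-tris(benzyloxy)phenyl]propan-1-one | c1c(OCc2ccccc2)cc(OCc2ccccc2)c([C@@H](c2ccc(OCc3ccccc3)cc2O)CC(=O)c2ccc(OCc3ccccc3)cc2)c1OCc1ccccc1
F6 | step 8 | (1R,3R)-3-[4-(benzyloxy)-2-hydroxyphenyl]-1-[4-(benzyloxy)phenyl]-3-[2,4,6-tris(benzyloxy)phenyl]propan-1-ol | c1c(OCc2ccccc2)cc(OCc2ccccc2)c([C@@H](c2ccc(OCc3ccccc3)cc2O)C[C@@H](O)c2ccc(OCc3ccccc3)cc2)c1OCc1ccccc1
F7 | step 9 | (2S,4R)-7-(benzyloxy)-2-[4-(benzyloxy)phenyl]-4-[3-bromo-2,4,6-tris(benzyloxy)phenyl]-3,4-dihydro-2H-chromene | Brc1c(OCc2ccccc2)cc(OCc2ccccc2)c([C@@H]2C[C@@H](c3ccc(OCc4ccccc4)cc3)Oc3cc(OCc4ccccc4)ccc32)c1OCc1ccccc1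
F8 | step 9 | N-methoxy-N-methyldodecanamide | CCCCCCCCCCCC(=O)N(C)OC
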